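**Retrosynthetic overview**
1. Target 28 comes from the N-Boc, O-silyl amino alcohol 23 by esterification with (2E,4E)-octa-2,4-dienoic acid 24, then removal of the silyl ether and the Boc group.
2. 23 comes from the hexahydroquinolinone 19 by three substrate-controlled reductions: C8a–OH (silane), C4=C4a (H2), C3=O (bulky borohydride).
3. Feature used: piperidine carbons C3, C4, C4a and C8a (C4a–C8a shared with the cyclohexane, oxygen on C3) are the four carbons of a furan fused to the carbocycle. 19 therefore comes from furan carbamate 17 by oxidative furan-to-piperidinone ring expansion that forms N1–C8a.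
4. 17 comes from the (S)-4-alkyl-tetrahydrobenzofuran 11 by C2 formylation, sulfinyl imine formation, MeMgBr addition and N-group exchange. 11 comes from ketone 7 and the Grignard reagent made from (R)-2-propyloxirane 1, by dehydration and asymmetric hydrogenation.
5. Ring order: the carbocycle and the furan are bought fused (7); the piperidine is the only ring made, in step 11.

Key step: step 11

Assumption: the side-chain hydroxyl is carried as a tert-butyldiphenylsilyl (TBDPS) ether so that it survives the HCl used to cleave the sulfinyl group and the BF3·OEt2 of step 12; in step 6 the ligand antipode is taken as the one that gives the (4S) centre, by analogy with 1-alkyl-3,4-dihydronaphthalenes.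

Abbreviation in names: "(5R)-5-(TBDPSO)octyl" = (5R)-5-[(tert-butyldiphenylsilyl)oxy]octyl.

**Route**

Step 1
Reactants: 1 (R)-2-propyloxirane
Product: 2 (4R)-oct-7-en-4-ol
Conditions: allylmagnesium bromide (1.3 equiv), CuBr·SMe2 (5 mol %), THF, −40 to 0 °C; then H2O
Reagents that add atoms: allylmagnesium bromide, C=CC[Mg]Br
Why: copper-catalysed SN2 opening of a terminal epoxide by a Grignard reagent occurs at the unsubstituted carbon, so the carbinol stereocentre is carried over untouched.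

Step 2
Reactants: 2 (4R)-oct-7-en-4-ol
Product: 3 tert-butyl{[(4R)-oct-7-en-4-yl]oxy}diphenylsilane
Conditions: TBDPSCl, imidazole, DMF, rt
Reagents that add atoms: tert-butyl(chloro)diphenylsilane, CC(C)(C)[Si](Cl)(c1ccccc1)c1ccccc1
Why: imidazole-promoted silylation of a secondary alcohol gives an ether that tolerates organometallics, brief HCl and Lewis acid at low temperature.

Step 3
Reactants: 3 tert-butyl{[(4R)-oct-7-en-4-yl]oxy}diphenylsilane
Product: 5 (5R)-5-(TBDPSO)octan-1-ol, via B-alkyl-9-borabicyclononane 4 (not isolated)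
Conditions: 9-BBN, THF, 0 °C to rt; then aq NaOH, H2O2, 0 °C
Reagents that add atoms: hydrogen peroxide, OO
Why: anti-Markovnikov hydroboration of the terminal alkene and oxidation of the C–B bond should give the primary alcohol only.

Step 4
Reactants: 5 (5R)-5-(TBDPSO)octan-1-ol
Product: 6 {[(4R)-8-bromooctan-4-yl]oxy}(tert-butyl)diphenylsilane
Conditions: CBr4, PPh3, CH2Cl2, 0 °C
Reagents that add atoms: carbon tetrabromide, BrC(Br)(Br)Br
Why: Appel bromination converts the primary alcohol to the bromide under neutral conditions that leave the silyl ether alone.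

Step 5
Reactants: 6 {[(4R)-8-bromooctan-4-yl]oxy}(tert-butyl)diphenylsilane; 7 6,7-dihydro-1-benzofuran-4(5H)-one
Product: 10 4-[(5R)-5-(TBDPSO)octyl]-6,7-dihydro-1-benzofuran, via Grignard reagent 8 (not isolated), via tertiary furylic alcohol 9 (not isolated)
Conditions: Mg turnings, THF, rt; add to 7 and LaCl3·2LiCl in THF, 0 °C; H2O; crude 9 with pTsOH·H2O (2 mol %), PhMe, rt
Reagents that add atoms: none
Why: Grignard 1,2-addition to the ketone (the lanthanum salt suppresses enolisation) gives a tertiary furylic alcohol that should lose water under trace acid (E1) to the endocyclic alkene conjugated with the furan.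

Step 6
Reactants: 10 4-[(5R)-5-(TBDPSO)octyl]-6,7-dihydro-1-benzofuran
Product: 11 (4S)-4-[(5R)-5-(TBDPSO)octyl]-4,5,6,7-tetrahydro-1-benzofuran
Conditions: H2 (50 bar), [Ir(cod)(L)][B(3,5-(CF3)2C6H3)4] (1 mol %), L = (S)-4-tert-butyl-2-[2-(di-o-tolylphosphanyl)phenyl]-4,5-dihydro-1,3-oxazole (antipode if needed), CH2Cl2, rt
Reagents that add atoms: none
Why: iridium-catalysed asymmetric hydrogenation of an unfunctionalised cyclic trisubstituted alkene with a chiral P,N ligand; the catalyst alone should set the C4 centre (S), the remote carbinol centre having no influence.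

Step 7
Reactants: 11 (4S)-4-[(5R)-5-(TBDPSO)octyl]-4,5,6,7-tetrahydro-1-benzofuran
Product: 13 (4S)-4-[(5R)-5-(TBDPSO)octyl]-4,5,6,7-tetrahydro-1-benzofuran-2-carbaldehyde, via 2-lithiofuran 12 (not isolated)
Conditions: n-BuLi, THF, −78 to 0 °C; DMF, −78 °C to rt; H2O
Reagents that add atoms: N,N-dimethylformamide, CN(C)C=O
Why: the only free α-position of the furan is lithiated selectively and the aryllithium is formylated by DMF.

Step 8
Reactants: 13 (4S)-4-[(5R)-5-(TBDPSO)octyl]-4,5,6,7-tetrahydro-1-benzofuran-2-carbaldehyde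
Product: 14 (S,E)-N-({(4S)-4-[(5R)-5-(TBDPSO)octyl]-4,5,6,7-tetrahydro-1-benzofuran-2-yl}methylidene)-2-methylpropane-2-sulfinamide
Conditions: (S)-tert-butanesulfinamide, Ti(OEt)4 (2 equiv), THF, rt
Reagents that add atoms: (S)-2-methylpropane-2-sulfinamide, CC(C)(C)[S@](=O)N
Why: titanium-mediated condensation of an aldehyde with tert-butanesulfinamide gives the (E)-N-sulfinyl aldimine, the alkoxide acting as Lewis acid and water scavenger.

Step 9
Reactants: 14 (S,E)-N-sulfinyl aldimine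
Product: 15 (S)-N-[(1R)-1-{(4S)-4-[(5R)-5-(TBDPSO)octyl]-4,5,6,7-tetrahydro-1-benzofuran-2-yl}ethyl]-2-methylpropane-2-sulfinamide
Conditions: MeMgBr (Et2O solution), CH2Cl2, −48 °C to rt; then H2O
Reagents that add atoms: methylmagnesium bromide, C[Mg]Br
Why: Grignard addition to an N-tert-butanesulfinyl aldimine in a non-coordinating solvent runs through a six-membered chair transition state with magnesium on the sulfinyl oxygen, and with the (S)-sulfinyl group the methyl should enter so that the new carbon is (R).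

Step 10
Reactants: 15 (S)-N-[(1R)-1-(furyl)ethyl]sulfinamide
Product: 17 tert-butyl N-[(1R)-1-{(4S)-4-[(5R)-5-(TBDPSO)octyl]-4,5,6,7-tetrahydro-1-benzofuran-2-yl}ethyl]carbamate, via ammonium chloride 16 (not isolated)
Conditions: HCl (4 M in dioxane, 2 equiv), MeOH, 0 °C, 20 min; evaporate; Boc2O, Et3N, CH2Cl2, 0 °C to rt
Reagents that add atoms: di-tert-butyl dicarbonate, CC(C)(C)OC(=O)OC(=O)OC(C)(C)C
Why: the N–S bond is cleaved by methanolic HCl within minutes, too briefly to touch the secondary TBDPS ether, and the liberated amine is acylated by Boc2O.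

Step 11
Reactants: 17 tert-butyl N-[(1R)-1-{(4S)-4-[(5R)-5-(TBDPSO)octyl]-4,5,6,7-tetrahydro-1-benzofuran-2-yl}ethyl]carbamate
Product: 19 tert-butyl (2R,5S,8aS)-8a-hydroxy-2-methyl-3-oxo-5-[(5R)-5-(TBDPSO)octyl]-3,5,6,7,8,8a-hexahydroquinoline-1(2H)-carboxylate (8a configuration provisional), via (Z)-ene-dione 18 (not isolated)
Conditions: mCPBA (1.1 equiv), CH2Cl2, 0 °C to rt
Reagents that add atoms: 3-chloroperbenzoic acid, OOC(=O)c1cccc(Cl)c1
Why: mCPBA epoxidises the electron-rich trialkylfuran at the bond bearing the aminoethyl group, and the epoxide opens with the ring oxygen to the (Z)-ene-1,4-dione 18, whose cis geometry is fixed by the furan. This is the aza-Achmatowicz rearrangement, the known oxidative ring expansion of 2-(α-acylaminoalkyl)furans to 6-hydroxy-2H-pyridin-3-ones. The carbamate nitrogen then adds to the C8a ketone (the former furan C7a) in a 6-exo-trig hemiaminal closure that forms N1–C8a and the piperidine ring, leaving the C3 ketone conjugated with C4=C4a. The only new stereocentre, C8a, forms reversibly and should settle with the hydroxyl pseudoaxial and cis to the C2 methyl, which is itself pseudoaxial to avoid 1,3-allylic strain with the Boc group; this centre is erased in step 12, and any open-chain 18 left at equilibrium converges there too. The step needs chemoselectivity only: the furan is by far the most electron-rich site (carbamate N–H, silyl ether and phenyl rings are inert to peracid), and one equivalent of oxidant at low temperature guards against over-oxidation. C2 and C5 are not involved and should keep their configuration under these near-neutral conditions.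

Step 12
Reactants: 19 N-Boc 8a-hydroxy hexahydroquinolin-3-one
Product: 21 tert-butyl (2R,5S,8aR)-2-methyl-3-oxo-5-[(5R)-5-(TBDPSO)octyl]-3,5,6,7,8,8a-hexahydroquinoline-1(2H)-carboxylate, via N-acyliminium ion 20 (not isolated)
Conditions: Et3SiH (5 equiv), BF3·OEt2 (2 equiv), CH2Cl2, −78 to −40 °C
Reagents that add atoms: none
Why: ionic hydrogenation of an N-acyl hemiaminal: BF3 ionises C8a–OH and the silane should deliver hydride axially, cis to the pseudoaxial C2 methyl and trans to the pseudoaxial C5 chain, so both groups direct to the same face and give (8aR).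

Step 13
Reactants: 21 N-Boc hexahydroquinolin-3-one (C4=C4a enone)
Product: 22 tert-butyl (2R,4aS,5S,8aR)-2-methyl-3-oxo-5-[(5R)-5-(TBDPSO)octyl]octahydroquinoline-1(2H)-carboxylate
Conditions: H2 (1 atm), Pd/C (10 wt %), EtOAc, rt
Reagents that add atoms: none
Why: heterogeneous syn hydrogenation of the enone C=C should take place on the face that carries H8a and is remote from the C5 chain, placing H4a cis to H8a and H5 (cis ring fusion, 4aS).

Step 14
Reactants: 22 N-Boc cis-octahydroquinolin-3-one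
Product: 23 tert-butyl (2R,3R,4aS,5S,8aR)-3-hydroxy-2-methyl-5-[(5R)-5-(TBDPSO)octyl]octahydroquinoline-1(2H)-carboxylate
Conditions: LiBH(s-Bu)3, THF, −78 °C; then aq NaOH, H2O2, 0 °C
Reagents that add atoms: none
Why: the bulky trialkylborohydride should approach the C3 carbonyl from the face opposite the adjacent C2 methyl, giving the (3R) alcohol cis to the methyl.

Step 15
Reactants: 23 N-Boc (3R)-alcohol; 24 (2E,4E)-octa-2,4-dienoic acid
Product: 26 tert-butyl (2R,3R,4aS,5S,8aR)-2-methyl-3-{[(2E,4E)-octa-2,4-dienoyl]oxy}-5-[(5R)-5-(TBDPSO)octyl]octahydroquinoline-1(2H)-carboxylate, via mixed anhydride 25 (not isolated)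
Conditions: 24, 2,4,6-trichlorobenzoyl chloride, Et3N, THF, rt; then 23, DMAP, PhMe, rt to 40 °C
Reagents that add atoms: none
Why: Yamaguchi esterification acylates hindered secondary alcohols through the mixed anhydride and the acylpyridinium ion, without disturbing the diene geometry or the C3 centre.

Step 16
Reactants: 26 N-Boc dienoate silyl ether
Product: 27 tert-butyl (2R,3R,4aS,5S,8aR)-5-[(5R)-5-hydroxyoctyl]-2-methyl-3-{[(2E,4E)-octa-2,4-dienoyl]oxy}octahydroquinoline-1(2H)-carboxylate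
Conditions: TBAF, AcOH (1:1), THF, rt
Reagents that add atoms: none
Why: buffered fluoride cleaves the Si–O bond while the nitrogen is still acylated, so the ester cannot migrate to nitrogen.

Step 17
Reactants: 27 N-Boc hydroxy dienoate
Product: 28 (2R,3R,4aS,5S,8aR)-5-[(5R)-5-hydroxyoctyl]-2-methyldecahydroquinolin-3-yl (2E,4E)-octa-2,4-dienoate (target)
Conditions: TFA/CH2Cl2 (1:4), 0 °C to rt; then aq NaHCO3
Reagents that add atoms: none
Why: acidolysis of the tert-butyl carbamate releases the secondary amine, and the mild bicarbonate work-up gives the free base without O-to-N acyl transfer.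

**Compound list**
1 | (R)-2-propyloxirane | CCC[C@@H]1CO1 | starting material
2 | (4R)-oct-7-en-4-ol | C=CCC[C@H](O)CCC | intermediate
3 | tert-butyl{[(4R)-oct-7-en-4-yl]oxy}diphenylsilane | C=CCC[C@H](O[Si](c1ccccc1)(c1ccccc1)C(C)(C)C)CCC | intermediate
4 | 9-[(5R)-5-(TBDPSO)octyl]-9-borabicyclo[3.3.1]nonane (not isolated) | C1CC2CCCC(C1)B2CCCC[C@H](O[Si](c1ccccc1)(c1ccccc1)C(C)(C)C)CCC | intermediate
5 | (5R)-5-(TBDPSO)octan-1-ol | OCCCC[C@H](O[Si](c1ccccc1)(c1ccccc1)C(C)(C)C)CCC | intermediate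
6 | {[(4R)-8-bromooctan-4-yl]oxy}(tert-butyl)diphenylsilane | BrCCCC[C@H](O[Si](c1ccccc1)(c1ccccc1)C(C)(C)C)CCC | intermediate
7 | 6,7-dihydro-1-benzofuran-4(5H)-one | O=C1CCCc2occc12 | starting material
8 | [(5R)-5-(TBDPSO)octyl]magnesium bromide (not isolated) | Br[Mg]CCCC[C@H](O[Si](c1ccccc1)(c1ccccc1)C(C)(C)C)CCC | intermediate
9 | 4-[(5R)-5-(TBDPSO)octyl]-4,5,6,7-tetrahydro-1-benzofuran-4-ol, both C4 epimers (not isolated) | OC1(CCCC[C@H](O[Si](c3ccccc3)(c3ccccc3)C(C)(C)C)CCC)CCCc2occc12 | intermediate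
10 | 4-[(5R)-5-(TBDPSO)octyl]-6,7-dihydro-1-benzofuran | c1cc2c(o1)CCC=C2CCCC[C@H](O[Si](c1ccccc1)(c1ccccc1)C(C)(C)C)CCC | intermediate
11 | (4S)-4-[(5R)-5-(TBDPSO)octyl]-4,5,6,7-tetrahydro-1-benzofuran | c1cc2c(o1)CCC[C@@H]2CCCC[C@H](O[Si](c1ccccc1)(c1ccccc1)C(C)(C)C)CCC | intermediate
12 | {(4S)-4-[(5R)-5-(TBDPSO)octyl]-4,5,6,7-tetrahydro-1-benzofuran-2-yl}lithium (not isolated) | [Li]c1cc2c(o1)CCC[C@@H]2CCCC[C@H](O[Si](c1ccccc1)(c1ccccc1)C(C)(C)C)CCC | intermediate
13 | (4S)-4-[(5R)-5-(TBDPSO)octyl]-4,5,6,7-tetrahydro-1-benzofuran-2-carbaldehyde | O=Cc1cc2c(o1)CCC[C@@H]2CCCC[C@H](O[Si](c1ccccc1)(c1ccccc1)C(C)(C)C)CCC | intermediate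
14 | (S,E)-N-({(4S)-4-[(5R)-5-(TBDPSO)octyl]-4,5,6,7-tetrahydro-1-benzofuran-2-yl}methylidene)-2-methylpropane-2-sulfinamide | CC(C)(C)[S@](=O)/N=C/c1cc2c(o1)CCC[C@@H]2CCCC[C@H](O[Si](c1ccccc1)(c1ccccc1)C(C)(C)C)CCC | intermediate
15 | (S)-N-[(1R)-1-{(4S)-4-[(5R)-5-(TBDPSO)octyl]-4,5,6,7-tetrahydro-1-benzofuran-2-yl}ethyl]-2-methylpropane-2-sulfinamide | C[C@@H](N[S@@](=O)C(C)(C)C)c1cc2c(o1)CCC[C@@H]2CCCC[C@H](O[Si](c1ccccc1)(c1ccccc1)C(C)(C)C)CCC | intermediate
16 | (1R)-1-{(4S)-4-[(5R)-5-(TBDPSO)octyl]-4,5,6,7-tetrahydro-1-benzofuran-2-yl}ethan-1-aminium chloride (not isolated) | C[C@@H]([NH3+])c1cc2c(o1)CCC[C@@H]2CCCC[C@H](O[Si](c1ccccc1)(c1ccccc1)C(C)(C)C)CCC.[Cl-] | intermediate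
17 | tert-butyl N-[(1R)-1-{(4S)-4-[(5R)-5-(TBDPSO)octyl]-4,5,6,7-tetrahydro-1-benzofuran-2-yl}ethyl]carbamate | C[C@@H](NC(=O)OC(C)(C)C)c1cc2c(o1)CCC[C@@H]2CCCC[C@H](O[Si](c1ccccc1)(c1ccccc1)C(C)(C)C)CCC | intermediate
18 | tert-butyl N-[(2R,4Z)-3-oxo-4-{(2S)-6-oxo-2-[(5R)-5-(TBDPSO)octyl]cyclohexylidene}butan-2-yl]carbamate (not isolated) | C[C@@H](NC(=O)OC(C)(C)C)C(=O)/C=C1\C(=O)CCC[C@@H]1CCCC[C@H](O[Si](c1ccccc1)(c1ccccc1)C(C)(C)C)CCC | intermediate
19 | tert-butyl (2R,5S,8aS)-8a-hydroxy-2-methyl-3-oxo-5-[(5R)-5-(TBDPSO)octyl]-3,5,6,7,8,8a-hexahydroquinoline-1(2H)-carboxylate (8a provisional) | O=C1C=C2[C@@H](CCCC[C@H](O[Si](c3ccccc3)(c3ccccc3)C(C)(C)C)CCC)CCC[C@@]2(O)N(C(=O)OC(C)(C)C)[C@@H]1C | intermediate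
20 | (2R,5S)-1-(tert-butoxycarbonyl)-2-methyl-3-oxo-5-[(5R)-5-(TBDPSO)octyl]-2,3,5,6,7,8-hexahydroquinolin-1-ium hydroxytrifluoroborate (not isolated) | O=C1C=C2[C@@H](CCCC[C@H](O[Si](c3ccccc3)(c3ccccc3)C(C)(C)C)CCC)CCCC2=[N+](C(=O)OC(C)(C)C)[C@@H]1C.O[B-](F)(F)F | intermediate
21 | tert-butyl (2R,5S,8aR)-2-methyl-3-oxo-5-[(5R)-5-(TBDPSO)octyl]-3,5,6,7,8,8a-hexahydroquinoline-1(2H)-carboxylate | O=C1C=C2[C@@H](CCCC[C@H](O[Si](c3ccccc3)(c3ccccc3)C(C)(C)C)CCC)CCC[C@H]2N(C(=O)OC(C)(C)C)[C@@H]1C | intermediate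
22 | tert-butyl (2R,4aS,5S,8aR)-2-methyl-3-oxo-5-[(5R)-5-(TBDPSO)octyl]octahydroquinoline-1(2H)-carboxylate | O=C1C[C@H]2[C@@H](CCCC[C@H](O[Si](c3ccccc3)(c3ccccc3)C(C)(C)C)CCC)CCC[C@H]2N(C(=O)OC(C)(C)C)[C@@H]1C | intermediate
23 | tert-butyl (2R,3R,4aS,5S,8aR)-3-hydroxy-2-methyl-5-[(5R)-5-(TBDPSO)octyl]octahydroquinoline-1(2H)-carboxylate | O[C@@H]1C[C@H]2[C@@H](CCCC[C@H](O[Si](c3ccccc3)(c3ccccc3)C(C)(C)C)CCC)CCC[C@H]2N(C(=O)OC(C)(C)C)[C@@H]1C | intermediate
24 | (2E,4E)-octa-2,4-dienoic acid | CCC/C=C/C=C/C(=O)O | starting material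
25 | (2E,4E)-octa-2,4-dienoic 2,4,6-trichlorobenzoic anhydride (not isolated) | CCC/C=C/C=C/C(=O)OC(=O)c1c(Cl)cc(Cl)cc1Cl | intermediate
26 | tert-butyl (2R,3R,4aS,5S,8aR)-2-methyl-3-{[(2E,4E)-octa-2,4-dienoyl]oxy}-5-[(5R)-5-(TBDPSO)octyl]octahydroquinoline-1(2H)-carboxylate | CCC/C=C/C=C/C(=O)O[C@@H]1C[C@H]2[C@@H](CCCC[C@H](O[Si](c3ccccc3)(c3ccccc3)C(C)(C)C)CCC)CCC[C@H]2N(C(=O)OC(C)(C)C)[C@@H]1C | intermediate
27 | tert-butyl (2R,3R,4aS,5S,8aR)-5-[(5R)-5-hydroxyoctyl]-2-methyl-3-{[(2E,4E)-octa-2,4-dienoyl]oxy}octahydroquinoline-1(2H)-carboxylate | CCC/C=C/C=C/C(=O)O[C@@H]1C[C@H]2[C@@H](CCCC[C@H](O)CCC)CCC[C@H]2N(C(=O)OC(C)(C)C)[C@@H]1C | intermediate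
28 | (2R,3R,4aS,5S,8aR)-5-[(5R)-5-hydroxyoctyl]-2-methyldecahydroquinolin-3-yl (2E,4E)-octa-2,4-dienoate | CCC/C=C/C=C/C(=O)O[C@@H]1C[C@H]2[C@@H](CCCC[C@H](O)CCC)CCC[C@H]2N[C@@H]1C | target

**Step count**
Total: 17 steps. Longest linear sequence: 17 steps (1 to 28; 7 and 24 are bought).

**Steps most likely to fail, with fallbacks**

Step 11 (key step). The peracid may over-oxidise the ene-dione (Baeyer–Villiger-type cleavage or a second oxidation), and closure of the Boc carbamate onto the hindered C8a ketone may be incomplete, so that open-chain 18 isomerises at the double bond. The fallback sets out from 17 and separates oxidation from ring closure. Oxidative 2,5-dimethoxylation of the furan with Br2 in MeOH (NaHCO3, −40 °C) should give the isolable bis-ketal tert-butyl N-[(1R)-1-{(4S)-2,7a-dimethoxy-4-[(5R)-5-(TBDPSO)octyl]-2,4,5,6,7,7a-hexahydro-1-benzofuran-2-yl}ethyl]carbamate F1, a masked ene-dione. Mild aqueous acid (PPTS, acetone–H2O, rt) then unveils the (Z)-ene-dione 18 with no oxidant present, and the carbamate closes to 19, where the route is rejoined.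

Step 13. Facial selectivity in the enone hydrogenation may be poor, because the C2 methyl and the C5 chain shield opposite faces of C4=C4a; the trans-fused isomer would result. The fallback sets out from 21 and reverses the order of the two reductions so that a hydroxyl group directs the hydrogen. Luche reduction (NaBH4, CeCl3·7H2O, MeOH, −78 °C) should add hydride to C3 anti to the pseudoaxial C2 methyl and give the allylic alcohol tert-butyl (2R,3R,5S,8aR)-3-hydroxy-2-methyl-5-[(5R)-5-(TBDPSO)octyl]-3,5,6,7,8,8a-hexahydroquinoline-1(2H)-carboxylate F2. Hydroxyl-directed homogeneous hydrogenation with [Ir(cod)(PCy3)(py)]PF6 (H2, CH2Cl2, rt) then delivers hydrogen to C4a from the face of the C3 hydroxyl, which is also the face of H8a. This gives 23 directly, so step 14 is not needed.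

Step 6. Enantiofacial discrimination by the iridium catalyst on this furan-fused alkene may be insufficient, and alkene isomerisation or partial furan saturation may compete. The fallback sets the C4 centre by conjugate addition and builds the furan afterwards. It sets out from Grignard reagent 8 (made from 6 in Et2O) and commercial cyclohex-2-en-1-one. Copper-catalysed asymmetric conjugate addition (CuBr·SMe2, (R)-1-[(S_P)-2-(diphenylphosphino)ferrocenyl]ethyldicyclohexylphosphine or its antipode, t-BuOMe, −75 °C) should give the regiodefined enolate bromomagnesium (3S)-3-[(5R)-5-(TBDPSO)octyl]cyclohex-1-en-1-olate F3. This is trapped in the same flask with allyl iodide (DMPU) as (2R,3S)-3-[(5R)-5-(TBDPSO)octyl]-2-(prop-2-en-1-yl)cyclohexan-1-one F4. Ozonolysis (O3, CH2Cl2, −78 °C; Me2S) gives 2-{(1R,6S)-2-oxo-6-[(5R)-5-(TBDPSO)octyl]cyclohexyl}acetaldehyde F5. Paal–Knorr cyclodehydration (pTsOH cat., PhMe, rt) closes the furan and returns to the route at 11.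

**Further compounds**
F1 | step 11 | tert-butyl N-[(1R)-1-{(4S)-2,7a-dimethoxy-4-[(5R)-5-(TBDPSO)octyl]-2,4,5,6,7,7a-hexahydro-1-benzofuran-2-yl}ethyl]carbamate (mixture at C2 and C7a) | C[C@@H](NC(=O)OC(C)(C)C)C1(OC)C=C2[C@@H](CCCC[C@H](O[Si](c3ccccc3)(c3ccccc3)C(C)(C)C)CCC)CCCC2(OC)O1
F2 | step 13 | tert-butyl (2R,3R,5S,8aR)-3-hydroxy-2-methyl-5-[(5R)-5-(TBDPSO)octyl]-3,5,6,7,8,8a-hexahydroquinoline-1(2H)-carboxylate | O[C@@H]1C=C2[C@@H](CCCC[C@H](O[Si](c3ccccc3)(c3ccccc3)C(C)(C)C)CCC)CCC[C@H]2N(C(=O)OC(C)(C)C)[C@@H]1C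
F3 | step 6 | bromomagnesium (3S)-3-[(5R)-5-(TBDPSO)octyl]cyclohex-1-en-1-olate | Br[Mg]OC1=C[C@@H](CCCC[C@H](O[Si](c2ccccc2)(c2ccccc2)C(C)(C)C)CCC)CCC1
F4 | step 6 | (2R,3S)-3-[(5R)-5-(TBDPSO)octyl]-2-(prop-2-en-1-yl)cyclohexan-1-one | O=C1CCC[C@H](CCCC[C@H](O[Si](c2ccccc2)(c2ccccc2)C(C)(C)C)CCC)[C@H]1CC=C
F5 | step 6 | 2-{(1R,6S)-2-oxo-6-[(5R)-5-(TBDPSO)octyl]cyclohexyl}acetaldehyde | O=C1CCC[C@H](CCCC[C@H](O[Si](c2ccccc2)(c2ccccc2)C(C)(C)C)CCC)[C@H]1CC=O
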